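Ring A is grown on the diaryl ether oxygen instead of being coupled to ring B as an arene. Its aryloxy carbon C6 is flanked by C1 (pentyl) and C5 (OH), the place that the central carbon of an acetoacetate takes in a Michael–Claisen resorcinol construction. The crowded O–C6 bond is therefore formed early, by SN2 alkylation of a ring B phenol. A single base-mediated annulation of the resulting aryloxyacetoacetate with ethyl oct-2-ynoate then creates C6–C1 and C3–C4 and closes ring A as a cyclohexenedione blocked at C6, which aromatizes once the C6 ester leaves. In the precursor, ring B is a tert-butyl benzoate bearing a pentynyl group as latent pentanoyl.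

Key step: step 7

Assumption: the target is taken as the open keto acid as drawn; on acidification it may equilibrate with its ring-closed 3-hydroxyphthalide tautomer, which is regarded as the same compound.

Step 1
Reactants: 1 5,7-dihydroxy-2,2-dimethyl-4H-1,3-benzodioxin-4-one
Product: 2 5-hydroxy-7-methoxy-2,2-dimethyl-4H-1,3-benzodioxin-4-one
Conditions: MeOH, PPh3, DIAD, THF, 0 °C to rt
Reagents that add atoms: methanol, CO
Why: Mitsunobu etherification, in which the C5 hydroxyl is tied up in a hydrogen bond to the ring carbonyl and is far less acidic, so only the free C7 hydroxyl should be methylated.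

Step 2
Reactants: 2 5-hydroxy-7-methoxy-2,2-dimethyl-4H-1,3-benzodioxin-4-one
Product: 3 7-methoxy-2,2-dimethyl-4-oxo-4H-1,3-benzodioxin-5-yl trifluoromethanesulfonate
Conditions: Tf2O, pyridine, CH2Cl2, 0 °C
Reagents that add atoms: trifluoromethanesulfonic anhydride, O=S(=O)(OS(=O)(=O)C(F)(F)F)C(F)(F)F
Why: O-sulfonylation of the only remaining phenol, a standard reaction for this chelated hydroxyl, should give an aryl triflate activated for cross-coupling by the ortho carbonyl group.

Step 3
Reactants: 3 7-methoxy-2,2-dimethyl-4-oxo-4H-1,3-benzodioxin-5-yl trifluoromethanesulfonate; 4 1-pentyne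
Product: 5 7-methoxy-2,2-dimethyl-5-(pent-1-yn-1-yl)-4H-1,3-benzodioxin-4-one
Conditions: PdCl2(PPh3)2 (cat.), CuI (cat.), Et3N, DMF, 50 °C, sealed vessel
Reagents that add atoms: none
Why: Sonogashira coupling, in which the electron-poor ortho-acyl aryl triflate adds readily to zerovalent palladium while the acetonide masks acid and phenol, so nothing can lactonize onto the new alkyne.

Step 4
Reactants: 5 7-methoxy-2,2-dimethyl-5-(pent-1-yn-1-yl)-4H-1,3-benzodioxin-4-one
Product: 6 tert-butyl 2-hydroxy-4-methoxy-6-(pent-1-yn-1-yl)benzoate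
Conditions: KOtBu (1.5 equiv), THF, 0 °C to rt; then AcOH
Reagents that add atoms: potassium tert-butoxide, CC(C)(C)[O-].[K+]
Why: Alkoxide ring opening of the benzodioxinone (acyl substitution, transesterification type), in which the tetrahedral intermediate collapses with loss of acetone to a salicylate phenoxide, so the opening is irreversible and should deliver the tert-butyl ester and the free phenol together.

Step 5
Reactants: 7 tert-butyl acetoacetate
Product: 8 tert-butyl 2-chloro-3-oxobutanoate (racemic)
Conditions: SO2Cl2 (1.0 equiv), CH2Cl2, 0 °C to rt, N2 sweep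
Reagents that add atoms: sulfuryl chloride, O=S(=O)(Cl)Cl
Why: Electrophilic α-chlorination of the enol of a β-keto ester with sulfuryl chloride is the standard access to 2-chloroacetoacetates, and one equivalent at 0 °C with removal of HCl should avoid dichlorination and spare the tert-butyl ester.

Step 6
Reactants: 6 tert-butyl 2-hydroxy-4-methoxy-6-(pent-1-yn-1-yl)benzoate; 8 tert-butyl 2-chloro-3-oxobutanoate
Product: 9 tert-butyl 2-[2-(tert-butoxycarbonyl)-5-methoxy-3-(pent-1-yn-1-yl)phenoxy]-3-oxobutanoate (racemic)
Conditions: K2CO3, DMF, 50 °C (8 in excess)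
Reagents that add atoms: none
Why: Williamson-type SN2 O-alkylation of a phenoxide by an α-chloro-β-keto ester is a known route to 2-aryloxyacetoacetates, the product rests as its enolate, and the tert-butyl benzoate should not undergo Dieckmann closure to a benzofuranone.

Step 7
Reactants: 9 tert-butyl 2-[2-(tert-butoxycarbonyl)-5-methoxy-3-(pent-1-yn-1-yl)phenoxy]-3-oxobutanoate; 10 ethyl oct-2-ynoate
Product: 12 tert-butyl 1-[2-(tert-butoxycarbonyl)-5-methoxy-3-(pent-1-yn-1-yl)phenoxy]-2,4-dioxo-6-pentylcyclohex-5-ene-1-carboxylate (racemic), via acyclic Michael adduct 11 (not isolated)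
Conditions: KOtBu (1.05 equiv), THF/tBuOH, 0 °C to 50 °C (10 in slight excess); then AcOH
Reagents that add atoms: none
Why: Michael–Claisen annulation: the potassium enolate of 9 adds through its central carbon (future C6) to the β-carbon of ynoate 10 (future C1), tert-butanol protonates the allenolate to alkenoate 11, whose geometric isomers interconvert under base, and tert-butoxide then reversibly deprotonates the acetyl methyl group (C4), which attacks the ethyl ester carbonyl (C3) of the Z isomer and expels ethoxide. The closest known reaction type is the Michael–Claisen synthesis of dihydroresorcinols and resorcinols from acetoacetates and crotonates or 2-alkynoates, here applied to a donor that bears an aryloxy group on the reacting carbon. Ring A closes in a 6-exo-trig mode (enolate carbon onto the ester carbonyl), and the released ethoxide deprotonates the new 1,3-dione, which makes the closure irreversible. The quaternary C6 forms without control and racemic, which does not matter because it becomes sp2 on aromatization. The step needs C- over O-attack, closure through the methyl group only and no acyl transfer elsewhere: connectivity allows a six-membered ring solely through C4, both other esters are tert-butyl and inert to enolates and alkoxides, and one equivalent of the non-nucleophilic KOtBu keeps free ethoxide, and with it retro-Claisen deacetylation, to a minimum.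

Step 8
Reactants: 12 tert-butyl 1-[2-(tert-butoxycarbonyl)-5-methoxy-3-(pent-1-yn-1-yl)phenoxy]-2,4-dioxo-6-pentylcyclohex-5-ene-1-carboxylate
Product: 14 2-(2,4-dihydroxy-6-pentylphenoxy)-4-methoxy-6-(pent-1-yn-1-yl)benzoic acid, via β-keto diacid 13 (not isolated)
Conditions: CF3CO2H, iPr3SiH (excess), CH2Cl2, 0 °C to rt, short reaction time
Reagents that add atoms: none
Why: Acidolysis of both tert-butyl esters, with the silane reducing the tert-butyl cation to isobutane before it can alkylate the new resorcinol, frees the β-keto acid at C6, which should decarboxylate through an enol that is already the phenol, so ring A aromatizes without an oxidant.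

Step 9
Reactants: 14 2-(2,4-dihydroxy-6-pentylphenoxy)-4-methoxy-6-(pent-1-yn-1-yl)benzoic acid
Product: 16 2-(2,4-dihydroxy-6-pentylphenoxy)-4-methoxy-6-pentanoylbenzoic acid (target), via (Z)-butylidenephthalide 15 (not isolated)
Conditions: DBU (0.3 equiv), MeCN, 80 °C, degassed; then aq. NaOH, rt; then aq. HCl to pH 3, 0 °C
Reagents that add atoms: sodium hydroxide (aqueous, net addition of water), [Na+].[OH-]
Why: Amine-base-mediated anti addition of the carboxylate to the alkyne in the 5-exo-dig mode, the known regiochemistry for 2-alkynylbenzoic acids, should give the (Z)-alkylidenephthalide, and hydroxide then opens this enol lactone so that the oxygen ends on the benzylic carbon and the pentanoyl group results after mild acidification.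

Compound list
1 | 5,7-dihydroxy-2,2-dimethyl-4H-1,3-benzodioxin-4-one | CC1(C)OC(=O)c2c(O)cc(O)cc2O1 | starting material
2 | 5-hydroxy-7-methoxy-2,2-dimethyl-4H-1,3-benzodioxin-4-one | CC1(C)OC(=O)c2c(O)cc(OC)cc2O1 | intermediate
3 | 7-methoxy-2,2-dimethyl-4-oxo-4H-1,3-benzodioxin-5-yl trifluoromethanesulfonate | CC1(C)OC(=O)c2c(OS(=O)(=O)C(F)(F)F)cc(OC)cc2O1 | intermediate
4 | 1-pentyne | CCCC#C | starting material
5 | 7-methoxy-2,2-dimethyl-5-(pent-1-yn-1-yl)-4H-1,3-benzodioxin-4-one | CCCC#Cc1cc(OC)cc2OC(C)(C)OC(=O)c12 | intermediate
6 | tert-butyl 2-hydroxy-4-methoxy-6-(pent-1-yn-1-yl)benzoate | CCCC#Cc1cc(OC)cc(O)c1C(=O)OC(C)(C)C | intermediate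
7 | tert-butyl acetoacetate (tert-butyl 3-oxobutanoate) | CC(=O)CC(=O)OC(C)(C)C | starting material
8 | tert-butyl 2-chloro-3-oxobutanoate (racemic) | CC(=O)C(Cl)C(=O)OC(C)(C)C | intermediate
9 | tert-butyl 2-[2-(tert-butoxycarbonyl)-5-methoxy-3-(pent-1-yn-1-yl)phenoxy]-3-oxobutanoate (racemic; key-step precursor) | CCCC#Cc1cc(OC)cc(OC(C(C)=O)C(=O)OC(C)(C)C)c1C(=O)OC(C)(C)C | intermediate
10 | ethyl oct-2-ynoate | CCCCCC#CC(=O)OCC | starting material
11 | 5-tert-butyl 1-ethyl (2Z)-4-acetyl-4-[2-(tert-butoxycarbonyl)-5-methoxy-3-(pent-1-yn-1-yl)phenoxy]-3-pentylpent-2-enedioate (racemic; Michael adduct, not isolated) | CCCCC/C(=C/C(=O)OCC)C(Oc1cc(OC)cc(C#CCCC)c1C(=O)OC(C)(C)C)(C(C)=O)C(=O)OC(C)(C)C | intermediate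
12 | tert-butyl 1-[2-(tert-butoxycarbonyl)-5-methoxy-3-(pent-1-yn-1-yl)phenoxy]-2,4-dioxo-6-pentylcyclohex-5-ene-1-carboxylate (racemic; key-step product) | CCCCCC1=CC(=O)CC(=O)C1(Oc1cc(OC)cc(C#CCCC)c1C(=O)OC(C)(C)C)C(=O)OC(C)(C)C | intermediate
13 | 1-[2-carboxy-5-methoxy-3-(pent-1-yn-1-yl)phenoxy]-2,4-dioxo-6-pentylcyclohex-5-ene-1-carboxylic acid (racemic; not isolated) | CCCCCC1=CC(=O)CC(=O)C1(Oc1cc(OC)cc(C#CCCC)c1C(=O)O)C(=O)O | intermediate
14 | 2-(2,4-dihydroxy-6-pentylphenoxy)-4-methoxy-6-(pent-1-yn-1-yl)benzoic acid | CCCCCc1cc(O)cc(O)c1Oc1cc(OC)cc(C#CCCC)c1C(=O)O | intermediate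
15 | (3Z)-3-butylidene-7-(2,4-dihydroxy-6-pentylphenoxy)-5-methoxy-2-benzofuran-1(3H)-one (not isolated) | CCC/C=C1\OC(=O)c2c(Oc3c(O)cc(O)cc3CCCCC)cc(OC)cc12 | intermediate
16 | 2-(2,4-dihydroxy-6-pentylphenoxy)-4-methoxy-6-pentanoylbenzoic acid | CCCCCc1cc(O)cc(O)c1Oc1cc(OC)cc(C(=O)CCCC)c1C(=O)O | target

Total step count: 9. Longest linear sequence: 8 steps (1 → 2 → 3 → 5 → 6 → 9 → 12 → 14 → 16); step 5 is a one-step side branch.

Steps most likely to fail

Step 7. The crowded tertiary enolate may add only sluggishly to the β-alkyl ynoate. The base could then deacetylate donor or adduct by retro-Claisen cleavage, the ynoate could oligomerize, or the alkenoate could fail to reach the geometry needed for ring closure. The fallback gives up the annulation and forms the diaryl ether by copper-catalysed O-arylation; it sets out from phenol 6 and comes back at acid 14. Commercial olivetol (5-pentylresorcinol) would be protected with MOMCl/iPr2NEt to 1,3-bis(methoxymethoxy)-5-pentylbenzene F1. Iodination with NIS in MeCN, expected at the ring position ortho to the pentyl group and para to an oxygen, would give 2-iodo-1,5-bis(methoxymethoxy)-3-pentylbenzene F2. Ullmann-type coupling of 6 with F2 (CuI, picolinic acid, K3PO4, DMSO, 90 °C) should give tert-butyl 2-[2,4-bis(methoxymethoxy)-6-pentylphenoxy]-4-methoxy-6-(pent-1-yn-1-yl)benzoate F3. HCl in MeOH would remove the acetals to give tert-butyl 2-(2,4-dihydroxy-6-pentylphenoxy)-4-methoxy-6-(pent-1-yn-1-yl)benzoate F4, and CF3CO2H/iPr3SiH would then free acid 14.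

Step 4. Acyl substitution by the bulky alkoxide at the dioxinone carbonyl may stall, or excess base may isomerize the propargylic position towards an allene. The fallback separates ring opening from esterification; it sets out from 5 and comes back at 6. Hydrolysis with KOH in DMSO/water at the lowest workable temperature would give 2-hydroxy-4-methoxy-6-(pent-1-yn-1-yl)benzoic acid F5. O-tert-butylation of the carboxyl group with tert-butyl 2,2,2-trichloroacetimidate in CH2Cl2/cyclohexane at rt, which does not depend on attack at the hindered carbonyl and leaves the chelated phenol alone, should then give 6.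

Step 6. The hydrogen-bonded phenoxide may displace chloride too slowly from a partner that is largely enolized under the base, so self-condensation of 8 could consume the reagent. The fallback replaces SN2 by carbenoid O–H insertion; it sets out from 6 (with 7) and comes back at 9. Diazo transfer to 7 (4-acetamidobenzenesulfonyl azide, Et3N, MeCN) would give tert-butyl 2-diazo-3-oxobutanoate F6. Slow addition of F6 to 6 with Rh2(OAc)4 (cat.) in CH2Cl2 at reflux should give 9 directly, since insertion into the phenol O–H bond is faster than attack on the hindered internal alkyne.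

Further compounds
F1 | step 7 | 1,3-bis(methoxymethoxy)-5-pentylbenzene | CCCCCc1cc(OCOC)cc(OCOC)c1
F2 | step 7 | 2-iodo-1,5-bis(methoxymethoxy)-3-pentylbenzene | CCCCCc1cc(OCOC)cc(OCOC)c1I
F3 | step 7 | tert-butyl 2-[2,4-bis(methoxymethoxy)-6-pentylphenoxy]-4-methoxy-6-(pent-1-yn-1-yl)benzoate | CCCCCc1cc(OCOC)cc(OCOC)c1Oc1cc(OC)cc(C#CCCC)c1C(=O)OC(C)(C)C
F4 | step 7 | tert-butyl 2-(2,4-dihydroxy-6-pentylphenoxy)-4-methoxy-6-(pent-1-yn-1-yl)benzoate | CCCCCc1cc(O)cc(O)c1Oc1cc(OC)cc(C#CCCC)c1C(=O)OC(C)(C)C
F5 | step 4 | 2-hydroxy-4-methoxy-6-(pent-1-yn-1-yl)benzoic acid | CCCC#Cc1cc(OC)cc(O)c1C(=O)O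
F6 | step 6 | tert-butyl 2-diazo-3-oxobutanoate | CC(=O)C(=[N+]=[N-])C(=O)OC(C)(C)C
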